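Assumption: the target has no stereocentre and no stereogenic double bond, so there is no enantiomer to select; 1 and 4 are taken as catalogue compounds.

**Retrosynthetic overview**
- Target 8 comes from 7 by chelation-controlled cleavage of the 5-O-methyl ether only (last step).
- 7 is cut at C2–C1′ into chromone 3 and 2-methoxy-1,4-benzoquinone 4. Both carbons are natively electrophilic (enone β-carbon and quinone β-carbon); C2 is inverted to a carbanion (2-zincated chromone 5, a β-acylvinyl / masked acyl anion).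
- The quinone delivers the B ring directly as the free 2′,5′-hydroquinone with 4′-OMe in place, so no B-ring protecting groups are needed.
- 3 comes from acetophenone 1 plus one carbon from DMF-DMA.
- Ring order: A ring bought intact, pyranone ring closed in step 1, B ring attached as a quinone and aromatised in step 2.

**Route**

Step 1
Reactants: 1 1-(2-hydroxy-3,4,5,6-tetramethoxyphenyl)ethan-1-one
Product: 3 5,6,7,8-tetramethoxy-4H-chromen-4-one, via enaminone 2 (not isolated)
Conditions: DMF-DMA (3 equiv), PhMe, 100 °C; then conc. HCl, CH2Cl2, 40 °C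
Reagents that add atoms: N,N-dimethylformamide dimethyl acetal, COC(OC)N(C)C
Why: Condensation of the methyl ketone with DMF-DMA gives the (E)-enaminone, and under acid the phenol adds to its β-carbon with loss of dimethylamine (enaminone route to chromones); no stereocentre is formed.

Step 2
Reactants: 3 5,6,7,8-tetramethoxy-4H-chromen-4-one; 4 2-methoxy-1,4-benzoquinone
Product: 7 2-(2,5-dihydroxy-4-methoxyphenyl)-5,6,7,8-tetramethoxy-4H-chromen-4-one, via diorganozinc 5 (not isolated), via silyl ether 6 (not isolated)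
Conditions: TMP2Zn·2MgCl2·2LiCl (0.6 equiv), THF, −30 °C, 1 h; then added to 4 (1.5 equiv), [RhCl(cod)]2 (3 mol %), TMSCl (2 equiv), THF, 0 → 25 °C; 1 M HCl work-up
Reagents that add atoms: none
Why: Proposed new method: carbonyl-bound MgCl2 makes the pyranone pyrylium-like so the TMP-zinc amide removes C2–H (the C–H α to the ring oxygen; Lewis-acid-assisted C2 zincation of chromones with TMP-zinc bases is, as far as I recall, known chemistry), which turns the natively electrophilic enone β-carbon into a β-acylvinyl/masked acyl anion that transmetalates to Rh(I) and inserts into the unsubstituted C5=C6 bond of 4 with the new bond at C5 (β to the C1 carbonyl, the one not deactivated by the vinylogous-ester OMe, which is where thiols, amines and Thiele acetoxylation attack this quinone), after which TMSCl traps the rhodium enolate and the adduct tautomerises to aromatic silyl ether 6 that excess quinone cannot re-oxidise; the closest known reaction type is the Hayashi–Miyaura-type Rh-catalysed 1,4-addition of aryl- and alkenylzinc reagents to enones in the presence of TMSCl, and no stereocentre is formed.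

Step 3
Reactants: 7 2-(2,5-dihydroxy-4-methoxyphenyl)-5,6,7,8-tetramethoxy-4H-chromen-4-one
Product: 8 2-(2,5-dihydroxy-4-methoxyphenyl)-5-hydroxy-6,7,8-trimethoxy-4H-chromen-4-one
Conditions: BCl3 (5 equiv), CH2Cl2, −78 → 0 °C; then H2O
Reagents that add atoms: none
Why: BCl3 chelates between the C4 carbonyl and the peri 5-OMe so chloride cleaves only that ether (chelation-controlled Lewis-acid demethylation, standard for 5-methoxyflavones), while the non-chelated 6-, 7-, 8- and 4′-methyl ethers survive at ≤0 °C and the two phenols are only borylated and released on aqueous work-up.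

**Compound list**

1 | 1-(2-hydroxy-3,4,5,6-tetramethoxyphenyl)ethan-1-one | CC(=O)c1c(O)c(OC)c(OC)c(OC)c1OC | starting material
2 | (E)-3-(dimethylamino)-1-(2-hydroxy-3,4,5,6-tetramethoxyphenyl)prop-2-en-1-one | CN(C)/C=C/C(=O)c1c(O)c(OC)c(OC)c(OC)c1OC | intermediate
3 | 5,6,7,8-tetramethoxy-4H-chromen-4-one | O=c1ccoc2c1c(OC)c(OC)c(OC)c2OC | intermediate
4 | 2-methoxy-1,4-benzoquinone (2-methoxycyclohexa-2,5-diene-1,4-dione) | COC1=CC(=O)C=CC1=O | starting material
5 | bis(5,6,7,8-tetramethoxy-4-oxo-4H-chromen-2-yl)zinc (as its MgCl2/LiCl complex) | COc1c(OC)c(OC)c(OC)c2oc([Zn]c3cc(=O)c4c(OC)c(OC)c(OC)c(OC)c4o3)cc(=O)c12 | intermediate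
6 | 2-[2-hydroxy-4-methoxy-5-(trimethylsilyloxy)phenyl]-5,6,7,8-tetramethoxy-4H-chromen-4-one | COc1cc(O)c(-c2cc(=O)c3c(OC)c(OC)c(OC)c(OC)c3o2)cc1O[Si](C)(C)C | intermediate
7 | 2-(2,5-dihydroxy-4-methoxyphenyl)-5,6,7,8-tetramethoxy-4H-chromen-4-one | COc1cc(O)c(-c2cc(=O)c3c(OC)c(OC)c(OC)c(OC)c3o2)cc1O | intermediate
8 | 2-(2,5-dihydroxy-4-methoxyphenyl)-5-hydroxy-6,7,8-trimethoxy-4H-chromen-4-one | COc1cc(O)c(-c2cc(=O)c3c(O)c(OC)c(OC)c(OC)c3o2)cc1O | target

**Totals**

Total step count: 3. Longest linear sequence: 3 (1 → 3 → 7 → 8).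

**Steps most likely to fail, with fallbacks**

Step 2 (highest risk). The Rh-catalysed addition of a chromon-2-yl zinc species to a quinone is untested. The organozinc may instead reduce the quinone by electron transfer, and the zincation could go to C3 if the carbonyl is not Lewis-acid-bound. The C2 assignment for the MgCl2-containing base rests on my recollection of the precedent and on the mechanistic argument; an I2 or D2O quench of an aliquot should confirm C2 metalation before 4 is added. The fallback sets out from 3, through the same zinc reagent 5, and comes back at 7. Commercial 2-methoxybenzene-1,4-diol F1 is benzylated (BnBr, K2CO3, DMF) to 1,4-bis(benzyloxy)-2-methoxybenzene F2. Iodination para to the methoxy group (NIS, cat. TFA, MeCN) gives 1,4-bis(benzyloxy)-2-iodo-5-methoxybenzene F3. Negishi coupling of 5 with F3 (Pd(dba)2, P(2-furyl)3, THF, 50 °C) gives 2-[2,5-bis(benzyloxy)-4-methoxyphenyl]-5,6,7,8-tetramethoxy-4H-chromen-4-one F4. Hydrogenolysis (H2, Pd/C, EtOAc) then returns to 7.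

Step 3. BCl3 may go on from the 5-OMe to the neighbouring 6-OMe, or attack the 4′-OMe next to the borylated 5′-OH. The fallback sets out from 3 and comes back at 8; it moves the demethylation to the chromone stage, where only one chelated ether and no B ring are present. BCl3 (CH2Cl2, 0 °C) on 3 gives 5-hydroxy-6,7,8-trimethoxy-4H-chromen-4-one F5. NaH and MOMCl in DMF give 6,7,8-trimethoxy-5-(methoxymethoxy)-4H-chromen-4-one F6. Zincation as in step 2 gives bis[6,7,8-trimethoxy-5-(methoxymethoxy)-4-oxo-4H-chromen-2-yl]zinc F7. Rh/TMSCl addition to 4 gives 2-[2-hydroxy-4-methoxy-5-(trimethylsilyloxy)phenyl]-6,7,8-trimethoxy-5-(methoxymethoxy)-4H-chromen-4-one F8, and mild aqueous work-up gives 2-(2,5-dihydroxy-4-methoxyphenyl)-6,7,8-trimethoxy-5-(methoxymethoxy)-4H-chromen-4-one F9. HCl in MeOH at 40 °C removes the MOM group and gives 8.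

Step 1. DMF-DMA may O-methylate the phenol, or the crowded enaminone may cyclise sluggishly. The fallback sets out from 1 and comes back at 3. Claisen formylation with ethyl formate and NaH (THF, 0 °C → rt), followed by acid work-up, gives racemic hemiacetal 2-hydroxy-5,6,7,8-tetramethoxychroman-4-one F10. Dehydration with cat. TsOH in toluene gives 3.

**Further compounds**

F1 | step 2 | 2-methoxybenzene-1,4-diol | COc1cc(O)ccc1O
F2 | step 2 | 1,4-bis(benzyloxy)-2-methoxybenzene | COc1cc(OCc2ccccc2)ccc1OCc1ccccc1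
F3 | step 2 | 1,4-bis(benzyloxy)-2-iodo-5-methoxybenzene | COc1cc(OCc2ccccc2)c(I)cc1OCc1ccccc1
F4 | step 2 | 2-[2,5-bis(benzyloxy)-4-methoxyphenyl]-5,6,7,8-tetramethoxy-4H-chromen-4-one | COc1cc(OCc2ccccc2)c(-c2cc(=O)c3c(OC)c(OC)c(OC)c(OC)c3o2)cc1OCc1ccccc1
F5 | step 3 | 5-hydroxy-6,7,8-trimethoxy-4H-chromen-4-one | O=c1ccoc2c1c(O)c(OC)c(OC)c2OC
F6 | step 3 | 6,7,8-trimethoxy-5-(methoxymethoxy)-4H-chromen-4-one | O=c1ccoc2c1c(OCOC)c(OC)c(OC)c2OC
F7 | step 3 | bis[6,7,8-trimethoxy-5-(methoxymethoxy)-4-oxo-4H-chromen-2-yl]zinc | COCOc1c(OC)c(OC)c(OC)c2oc([Zn]c3cc(=O)c4c(OCOC)c(OC)c(OC)c(OC)c4o3)cc(=O)c12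
F8 | step 3 | 2-[2-hydroxy-4-methoxy-5-(trimethylsilyloxy)phenyl]-6,7,8-trimethoxy-5-(methoxymethoxy)-4H-chromen-4-one | COCOc1c(OC)c(OC)c(OC)c2oc(-c3cc(O[Si](C)(C)C)c(OC)cc3O)cc(=O)c12
F9 | step 3 | 2-(2,5-dihydroxy-4-methoxyphenyl)-6,7,8-trimethoxy-5-(methoxymethoxy)-4H-chromen-4-one | COCOc1c(OC)c(OC)c(OC)c2oc(-c3cc(O)c(OC)cc3O)cc(=O)c12
F10 | step 1 | 2-hydroxy-5,6,7,8-tetramethoxychroman-4-one (racemic) | O=C1CC(O)Oc2c1c(OC)c(OC)c(OC)c2OC
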